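**Retrosynthetic overview**
1. Tangeretin ⇒ cut the O1–C8a aryl–oxygen bond of the pyranone (ring C). This gives the open-chain 1-(4-methoxyphenyl)-3-(2,3,4,5-tetramethoxyphenyl)propane-1,3-dione, in which C8a is still a plain aryl C–H; the ring is closed by dehydrogenative C–H/O–H coupling.
2. 1,3-Diketone ⇒ Claisen disconnection into 2',3',4',5'-tetramethoxyacetophenone and methyl 4-methoxybenzoate.
3. Acetophenone ⇒ Friedel–Crafts acetylation of symmetric 1,2,3,4-tetramethoxybenzene with acetic anhydride.
4. Ring order: rings A and B are bought as intact benzene rings; ring C is the only ring made and is closed last.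

Assumption: tangeretin is achiral (no stereocentre or other stereogenic element), so there is no configuration to set or protect.
Assumption: only species that build up in the flask before the next operation are numbered; fleeting mechanistic intermediates are described in the Why lines.

**Step 1**
Reactants: 1 1,2,3,4-tetramethoxybenzene; 2 acetic anhydride
Product: 3 1-(2,3,4,5-tetramethoxyphenyl)ethan-1-one
Conditions: Ac2O (1.5 equiv), Bi(OTf)3 (5 mol %), MeNO2, 60 °C
Reagents that add atoms: acetic anhydride (2), CC(=O)OC(C)=O
Why: Friedel–Crafts acylation of a strongly activated ring whose two free positions are equivalent by symmetry, so only one ketone can form; the acetyl group blocks a second acylation, and the catalytic triflate (unlike stoichiometric AlCl3) should not cleave the methoxy group ortho to the new ketone; no stereocentre is formed.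

**Step 2**
Reactants: 3 1-(2,3,4,5-tetramethoxyphenyl)ethan-1-one; 4 methyl 4-methoxybenzoate
Product: 6 1-(4-methoxyphenyl)-3-(2,3,4,5-tetramethoxyphenyl)propane-1,3-dione, via sodium diketonate 5 (not isolated)
Conditions: NaH (2.5 equiv), 4 (1.3 equiv), THF, reflux; then 1 M HCl, 0 °C
Reagents that add atoms: methyl 4-methoxybenzoate (4), COC(=O)c1ccc(OC)cc1; NaH, [Na+].[H-] (sodium only in intermediate 5, removed by the HCl quench)
Why: Crossed Claisen condensation in which the non-enolisable ester 4 can only be the acceptor and irreversible deprotonation of the product to the chelated diketonate 5 drives the equilibrium; the aryl methyl ethers are inert to NaH, and no stereocentre is formed (6 exists mainly as the chelated enol).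

**Step 3**
Reactants: 6 1-(4-methoxyphenyl)-3-(2,3,4,5-tetramethoxyphenyl)propane-1,3-dione
Product: 7 tangeretin (5,6,7,8-tetramethoxy-2-(4-methoxyphenyl)-4H-chromen-4-one)
Conditions: undivided cell, graphite anode, Pt cathode, nBu4NPF6 (0.1 M), HFIP/CH2Cl2 (4:1), 0.02 M, 5 mA/cm2, 2.2 F/mol, rt
Reagents that add atoms: none
Why: Proposed new method: anodic dehydrogenative aryl C–H/enol O–H coupling that closes ring C by forming the O1–C8a bond — the tetramethoxyaryl ketone ring is the most easily oxidised site (estimated about +1.5 V against about +1.9 V for the anisoyl ring), HFIP stabilises its radical cation and breaks the intramolecular enol hydrogen bond so that the anisoyl-side enol oxygen can swing onto the only C–H of ring A (ortho to the acyl group, ortho and para to methoxy groups), and six-membered closure there is made irreversible by loss of a second electron and a proton to give the aromatic chromone while the protons leave as H2 at the cathode; the closest known reaction types are the anodic or photoredox dehydrogenative lactonisation of biaryl-2-carboxylic acids to benzocoumarins, the anodic cyclisation of anilides to benzoxazoles and the FeCl3-mediated oxidative closure of electron-rich α-aryl ketones to benzofurans, none of which to my knowledge has been used to close a 4-pyranone from a 1,3-diaryl-1,3-diketone; no stereocentre is formed.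

**Compound list**
1 | 1,2,3,4-tetramethoxybenzene | COc1ccc(OC)c(OC)c1OC | starting material
2 | acetic anhydride | CC(=O)OC(C)=O | starting material
3 | 1-(2,3,4,5-tetramethoxyphenyl)ethan-1-one (2',3',4',5'-tetramethoxyacetophenone) | CC(=O)c1cc(OC)c(OC)c(OC)c1OC | intermediate
4 | methyl 4-methoxybenzoate | COC(=O)c1ccc(OC)cc1 | starting material
5 | sodium (Z)-1-(4-methoxyphenyl)-3-oxo-3-(2,3,4,5-tetramethoxyphenyl)prop-1-en-1-olate (chelated sodium diketonate of 6) | [Na+].[O-]/C(=C\C(=O)c1cc(OC)c(OC)c(OC)c1OC)c1ccc(OC)cc1 | intermediate
6 | 1-(4-methoxyphenyl)-3-(2,3,4,5-tetramethoxyphenyl)propane-1,3-dione | COc1ccc(cc1)C(=O)CC(=O)c1cc(OC)c(OC)c(OC)c1OC | intermediate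
7 | tangeretin, 5,6,7,8-tetramethoxy-2-(4-methoxyphenyl)-4H-chromen-4-one (achiral) | COc1ccc(-c2cc(=O)c3c(OC)c(OC)c(OC)c(OC)c3o2)cc1 | target

**Total step count:** 3
**Longest linear sequence:** 3 steps (1 → 3 → 6 → 7)

**Steps most likely to fail, with fallbacks**

Step 3 (the proposed new step; highest risk). Three failure modes are foreseeable:
- Attack of the enol oxygen at the methoxy-bearing ortho carbon of ring A instead of the C–H carbon, leading to quinone-ketal or demethoxylated by-products.
- Oxidation of the enol or diketonate followed by carbon–carbon dimerisation.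
- Over-oxidation of the product, which is also electron-rich.

The fallback uses known chemistry, sets out from 3 and comes back to the route at 7. Ring bromination of 3 at its only free aromatic position (NBS, MeCN, 0 °C to rt) gives 1-(2-bromo-3,4,5,6-tetramethoxyphenyl)ethan-1-one F6. Claisen condensation of this ketone with 4 (NaH, THF, reflux) gives sodium (Z)-3-(2-bromo-3,4,5,6-tetramethoxyphenyl)-1-(4-methoxyphenyl)-3-oxoprop-1-en-1-olate F7. Quenching with 1 M HCl gives 1-(2-bromo-3,4,5,6-tetramethoxyphenyl)-3-(4-methoxyphenyl)propane-1,3-dione F8. Intramolecular Ullmann-type O-arylation of the enolate (CuI 10 mol %, K2CO3, DMF, 110 °C) then closes ring C by displacing bromide and gives 7.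

Step 2 (moderate risk). The electron-rich ester 4 is a sluggish acceptor, and self-condensation of 3 can compete. The fallback replaces acylation by aldol addition and oxidation; it sets out from 3 and comes back at 6. Deprotonation with LiN(i-Pr)2 (THF, −78 °C) gives lithium 1-(2,3,4,5-tetramethoxyphenyl)ethen-1-olate F3. Addition of 4-methoxybenzaldehyde gives racemic lithium 1-(4-methoxyphenyl)-3-oxo-3-(2,3,4,5-tetramethoxyphenyl)propan-1-olate F4. An acetic acid quench at −78 °C gives racemic 3-hydroxy-3-(4-methoxyphenyl)-1-(2,3,4,5-tetramethoxyphenyl)propan-1-one F5. Oxidation of this benzylic β-hydroxy ketone with IBX (EtOAc, 75 °C) removes the transient stereocentre and gives 6.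

Step 1 (lowest risk). Conversion may stall through product binding to the catalyst, or the methoxy group ortho to the ketone may be partly cleaved. The fallback replaces electrophilic substitution by directed ortho-metalation; it sets out from 1 and comes back at 3. Treatment with n-BuLi/TMEDA (THF, 0 °C) lithiates one of the two equivalent positions next to a methoxy group and gives (2,3,4,5-tetramethoxyphenyl)lithium F1. Addition of N-methoxy-N-methylacetamide at −78 °C gives the chelated, racemic tetrahedral adduct lithium 1-[methoxy(methyl)amino]-1-(2,3,4,5-tetramethoxyphenyl)ethan-1-olate F2. This adduct collapses on aqueous HCl quench to 3 without over-addition.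

**Further compounds**
F1 | step 1 | (2,3,4,5-tetramethoxyphenyl)lithium | [Li]c1cc(OC)c(OC)c(OC)c1OC
F2 | step 1 | lithium 1-[methoxy(methyl)amino]-1-(2,3,4,5-tetramethoxyphenyl)ethan-1-olate (racemic) | [Li+].[O-]C(C)(N(C)OC)c1cc(OC)c(OC)c(OC)c1OC
F3 | step 2 | lithium 1-(2,3,4,5-tetramethoxyphenyl)ethen-1-olate | [Li+].[O-]C(=C)c1cc(OC)c(OC)c(OC)c1OC
F4 | step 2 | lithium 1-(4-methoxyphenyl)-3-oxo-3-(2,3,4,5-tetramethoxyphenyl)propan-1-olate (racemic) | [Li+].[O-]C(CC(=O)c1cc(OC)c(OC)c(OC)c1OC)c1ccc(OC)cc1
F5 | step 2 | 3-hydroxy-3-(4-methoxyphenyl)-1-(2,3,4,5-tetramethoxyphenyl)propan-1-one (racemic) | OC(CC(=O)c1cc(OC)c(OC)c(OC)c1OC)c1ccc(OC)cc1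
F6 | step 3 | 1-(2-bromo-3,4,5,6-tetramethoxyphenyl)ethan-1-one | CC(=O)c1c(Br)c(OC)c(OC)c(OC)c1OC
F7 | step 3 | sodium (Z)-3-(2-bromo-3,4,5,6-tetramethoxyphenyl)-1-(4-methoxyphenyl)-3-oxoprop-1-en-1-olate | [Na+].[O-]/C(=C\C(=O)c1c(Br)c(OC)c(OC)c(OC)c1OC)c1ccc(OC)cc1
F8 | step 3 | 1-(2-bromo-3,4,5,6-tetramethoxyphenyl)-3-(4-methoxyphenyl)propane-1,3-dione | COc1ccc(cc1)C(=O)CC(=O)c1c(Br)c(OC)c(OC)c(OC)c1OC
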